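## Remarks on the structures and assumptions

- **Numbering.** C1 is the quaternary carbinol, C2 the ketone, C3 the CH2, C4 the carbinol, C5 the benzoate carbon, C6 the carbinol and C7 the exocyclic CH2. These atoms keep their numbers in every intermediate.
- **Stereochemistry.** The target is (1S,4R,5R,6S). C1–OH and C6–OH are cis; C4–OH and C5–OBz are cis to each other and trans to C6–OH. A lactone with a (4R) carbinol carbon and a (Z)-enol ether maps through a boat onto exactly this C1/C6 pair, so the configurations of the rearrangement precursor and of the rearranged acid stand as drawn.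
- **Correction of the precursor name.** The rearranging lactone has a seven-carbon aldonic chain. It is a 4,6-dideoxy-hept-6-enono-1,5-lactone whose C6=C7 is the enol ether. A hexono-1,5-lactone with an added vinyl group on the ring carbinol carbon would have one carbon too many and a quaternary C4.
- **Correction on C2.** C2 is not indifferent before it becomes the ketone. The alkenyl arm on C4 can stand axial without a syn-axial oxygen (which would also face the inward tert-butoxy group) only if C2–O is trans to it. The D-pentose supplies this relationship.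
- **Improved precursor.** O1 and O2 are carried as one isopropylidene acetal instead of two different ethers, for four reasons:
  - No differentiation is needed: after the shift O1 is tertiary and O2 secondary, so oxidation tells them apart.
  - The acetal goes on in one step and gives the lactol directly.
  - In the ketene acetal the dioxolane holds C2–O near the nodal plane, which disfavours E1cB, and so forces the trans alkenyl arm axial.
  - Both spectator groups leave in one mild hydrolysis and no hydrogenolysis is needed.
- **Assumption.** tert-Butoxyacetylene is taken as purchasable and is kept at or below room temperature, since tert-butyl ynol ethers fragment to ketenes on heating.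

## Structural features

The target is one cyclohexanone ring (C1–C6) with a single exocyclic carbon, C7, on C1. C1 is a fully substituted carbinol bearing the CH2OBz arm and lies between the C2 ketone and the C6 carbinol. C3 is the only methylene; C4 (free OH), C5 (benzoate), C6 (free OH) and C1 form four contiguous stereocentres. The C4 hydroxyl is β to the ketone (dehydration, retro-aldol), C1/C2 form a tertiary α-ketol, and both benzoates sit next to free hydroxyls, so acyl migration is possible and a benzoate reaching O4 would be eliminated. The end game must therefore avoid base and use strong acid only briefly. The real difficulty is the quaternary C1 next to C6, both oxygenated and cis, together with telling six oxygen functions apart. The key step exploits the array C7–C1–C6–C5=C4 of a cyclohex-4-ene precursor: a γ,δ-unsaturated acid whose C1–C6 bond is a Claisen bond. Because C4 is already tied to C1 through C2–C3, the ester oxygen must sit on C4, in a δ-lactone C7(=O)–O–C4 carrying a (Z)-alkoxyvinyl arm C5=C6.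

## Logic of the disconnections

22 ⇒ 21. The O–C bond of the tert-butyl ether on O6 is cut last, so the final step only unmasks. The demand is an acid that ionises the ether without dehydrating the C2/C4 aldol unit.

21 ⇒ 20. The benzoyl–O5 bond is cut, so that O4 and O5 come from one cis-diol. The forward step must acylate O5 only, because an ester on O4 would be β to the ketone.

20 ⇒ 19. The C4–O and C5–O bonds are cut together, back to the C4=C5 double bond. Two stereocentres disappear. The reagent must add anti to O6, and 19 must not slip into conjugation.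

19 ⇒ 18. No skeletal bond is cut; the C2 carbonyl is traced to a carbinol, since the Claisen substrate needs sp3 C2. The oxidation must be neutral; the tertiary O1–H cannot react.

18 ⇒ 17. The two acetal C–O bonds are re-formed, tying O1 and O2 together. One group then protects two hydroxyls. Its hydrolysis must spare the tert-butyl ether and the primary benzoate.

17 ⇒ 16. The benzoyl–O7 bond is cut. 16 has a single free hydroxyl, so the forward acylation needs no selectivity.

16 ⇒ 15. C7 is returned to the carboxyl level. A carboxyl on C1 with a C4=C5 alkene is the retron of an ester-enolate Claisen shift. The forward step is hydride reduction of a hindered acid.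

15 ⇒ 12. The C1–C6 bond is cut and the C4–O bond to the carboxyl oxygen restored, the alkene moving to C5=C6. The quaternary centre, its neighbour and the carbocycle vanish at once. What remains is a monocyclic lactone ruled by one carbinol centre and one alkene geometry. The forward step needs ketene acetal 13 without β-elimination, a boat-shaped concerted shift, and retention of the Z geometry.

12 ⇒ 11. The two vinylic C–H bonds are removed, giving the alkyne. The forward step needs syn semi-hydrogenation without C–O hydrogenolysis.

11 ⇒ 8. The acyl C7–O4 bond is cut and C7 lowered to the alcohol. The result is an open-chain diol. The primary alcohol must be oxidised beside a propargylic alcohol and an ynol ether, without acid.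

8 ⇒ 6. The C4–H bond is cut, taking the carbinol back to the ketone level, stored as hemiketal 6. A chiral reagent must deliver hydride to give the (4R) centre.

6 ⇒ 3 + 4. The C4–C5 bond between carbonyl carbon and alkyne is cut. This splits the skeleton into its two building blocks. The acetylide must add only once.

3 ⇒ 2. The lactone carbonyl is taken back to the lactol. This is a plain oxidation in the forward sense.

2 ⇒ 1. The two acetal C–O bonds are cut, reaching the pentose. The forward acetalisation must select the cis-3,4-diol of the pyranose form.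

## Other disconnections considered

Alternative 1: The C4–C5 bond is cut, leading to dialdehyde A1, which carries the C1/C6 acetonide, the C2 dioxolane ketal and the C7 benzoate. In the forward sense SmI2 (divalent samarium) in THF/tert-butanol would couple the two ketyls to cis-diol A2.
- In favour: one step closes the ring and sets C4 and C5 as the required cis-diol under neutral conditions; the rigid acetonide should steer the diol anti to O6; no osmylation is needed.
- Against: C1 and C6 must already be present in A1, so the hardest centre is left to earlier branched-chain chemistry. The C5 formyl group is α to an acetal oxygen, so loss of alkoxide from the ketyl can compete. The regioselective O5 benzoylation and an acidic double deacetalisation of the aldol remain.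
- Comparison: the chosen plan forms the congested C1–C6 bond and the ring together, whereas this one forms the least hindered ring bond. Its radical coupling rests on chelation and substrate bias, while the sigmatropic shift copies one carbinol centre and one alkene geometry. On the back end Alternative 1 is the better plan (fewer steps after the key step, diol made directly). On O4/O5 differentiation it is only the equal. Its front end should be longer.

Alternative 2: The C1–C7 bond is cut, leading to ketone A3. Dimethylsulfoxonium methylide (Me3S(O)I, NaH) would give spiro-oxirane A4, whose opening at CH2 by benzoate would deliver C7–OBz and the C1 hydroxyl.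
- In favour: the ring can come from a chiral-pool cyclohexane and need not be built. Oxirane opening installs the C7 benzoate and the tertiary alcohol in one operation, which is better than the reduction/benzoylation pair of the chosen plan. No acid-labile enol ether is handled.
- Against: the C1 configuration depends on face selection at a ketone flanked by a ketal carbon and a silyloxy carbon, and the sense relative to O6 is not secured. A3 is a β-alkoxy ketone under strongly basic conditions, so epimerisation at C6 and E1cB loss of O5 threaten. Four kinds of protecting group must later be exchanged or removed.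
- Comparison: both plans address C1. This one relies on external reagent approach, the chosen one on intramolecular chirality transfer. Overall step count is probably equal or higher because of the protecting-group traffic.

Alternative 3: The C3–C4 bond is cut, leading to the C-branched hex-5-enopyranoside A5. Hg(OCOCF3)2 (divalent mercury) in aqueous acetone would hydrate the enol ether, open the hemiketal and close the C3 enolate onto the C4 aldehyde to give cyclohexanone A6.
- In favour: C1, C5, C6 and both benzoates are fixed on the sugar before ring closure. A6 is one hydrogenolysis from the target, the shortest end game of all plans and clearly better than the chosen one. The aldol is made under mild aqueous conditions, and the new hydroxyl usually comes out trans to the C6 substituent, as required.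
- Against: A5 needs a stereoselective chain branching at a quaternary carbinol next to the enol ether, which is a long sugar sequence. The C4 centre depends on a substrate-sensitive aldol closure. A mercury salt is used.
- Comparison: this plan closes the ring at the unfunctionalised C3–C4 bond by an enolate aldol; the chosen plan closes at C1–C6 by a pericyclic shift. Both take absolute configuration from one cheap sugar and are equal on that point. The chosen plan reaches the quaternary centre from a plain pentose in fewer front-end steps.

Key step: step 7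

## Steps

Step 1
Reactants: 1 2-deoxy-D-ribose
Product: 2 2-deoxy-3,4-O-isopropylidene-D-erythro-pentopyranose (lactol; both anomers)
Conditions: 2-methoxypropene, PPTS (cat.), EtOAc, 0 °C → rt
Reagents that add atoms: 2-methoxypropene, COC(C)=C
Why: Acid-catalysed isopropylidene acetal formation: the cis-3,4-diol of the pyranose form closes a dioxolane while the anomeric hydroxyl stays free; no stereocentre is touched, so the D-erythro pair (future O1 and O2) is carried on unchanged.

Step 2
Reactants: 2 2-deoxy-3,4-O-isopropylidene-D-erythro-pentopyranose
Product: 3 2-deoxy-3,4-O-isopropylidene-D-erythro-pentono-1,5-lactone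
Conditions: TEMPO (cat.), PhI(OAc)2, CH2Cl2, rt
Reagents that add atoms: none
Why: Nitroxyl-catalysed oxidation of a lactol to the lactone; the hemiacetal carbinol is the only oxidisable position and the acetal tolerates the acetic acid that is set free.

Step 3
Reactants: 3 2-deoxy-3,4-O-isopropylidene-D-erythro-pentono-1,5-lactone; 4 tert-butoxyacetylene
Product: 6 1-C-(tert-butoxyethynyl)-2-deoxy-3,4-O-isopropylidene-D-erythro-pentopyranose (cyclic hemiketal; both anomers), via lithium tert-butoxyacetylide 5 (not isolated)
Conditions: 4, n-BuLi, THF, −78 °C; then 3, −78 °C; aq. NH4Cl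
Reagents that add atoms: none
Why: 1,2-Addition of a lithium alkynide to a lactone stops at the tetrahedral lithium hemiketal at −78 °C, so one alkynyl group is attached and the C4–C5 bond is formed; the hemiketal centre is not a lasting stereocentre because it is trigonal in the open form.

Step 4
Reactants: 6 1-C-(tert-butoxyethynyl)-2-deoxy-3,4-O-isopropylidene-D-erythro-pentopyranose
Product: 8 (3R,5S,6R)-1-tert-butoxy-5,6-(isopropylidenedioxy)hept-1-yne-3,7-diol, via open-chain hydroxy ynone 7 (not isolated)
Conditions: Ru[(R,R)-Tsdpen](p-cymene) (2 mol%), i-PrOH, rt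
Reagents that add atoms: none
Why: Noyori asymmetric transfer hydrogenation of an alkynyl ketone: the hemiketal opens to 7 and the chiral Ru–H/N–H unit delivers hydride to the face that places the alkynyl group in the site normally taken by an aryl group, which with the (R,R)-ligand should give the (4R) carbinol (O4 syn to O2); base-free 2-propanol avoids conjugate addition to the push–pull ynone and acid-triggered rearrangement of the ynol ether.

Step 5
Reactants: 8 (3R,5S,6R)-1-tert-butoxy-5,6-(isopropylidenedioxy)hept-1-yne-3,7-diol
Product: 11 (3S,4S,6R)-6-(tert-butoxyethynyl)-3,4-(isopropylidenedioxy)oxan-2-one, via hydroxy aldehyde 9 (not isolated), via six-membered lactol 10 (not isolated)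
Conditions: [Cu(MeCN)4]OTf (5 mol%), 2,2'-bipyridine, TEMPO, N-methylimidazole, MeCN, air, rt
Reagents that add atoms: none
Why: Copper/nitroxyl aerobic oxidative lactonisation of a 1,5-diol: the unhindered primary carbinol C7 is oxidised to 9, O4 closes lactol 10 and a second oxidation gives the δ-lactone; the secondary propargylic alcohol is left alone and the medium contains neither acid nor an electrophilic oxidant that would attack the ynol ether, so C4 is untouched.

Step 6
Reactants: 11 (3S,4S,6R)-6-(tert-butoxyethynyl)-3,4-(isopropylidenedioxy)oxan-2-one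
Product: 12 (3S,4S,6R)-6-[(Z)-2-tert-butoxyethenyl]-3,4-(isopropylidenedioxy)oxan-2-one (cis-fused acetonide on C1/C2, alkenyl arm on C4 trans to O2)
Conditions: H2 (1 atm), Pd/CaCO3 poisoned with Pb(OAc)2 (Lindlar catalyst), quinoline, EtOAc, rt
Reagents that add atoms: none
Why: Lindlar semi-hydrogenation: syn delivery of H2 from the poisoned palladium surface gives the (Z)-enol ether, and quinoline holds back over-reduction and hydrogenolysis of the propargylic C–O bond; the acid-labile product is filtered and used directly.

Step 7
Reactants: 12 (3S,4S,6R)-6-[(Z)-2-tert-butoxyethenyl]-3,4-(isopropylidenedioxy)oxan-2-one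
Product: 15 (1R,2S,6S)-2-tert-butoxy-1,6-(isopropylidenedioxy)cyclohex-3-ene-1-carboxylic acid, via trimethylsilyl ketene acetal 13 (not isolated), via trimethylsilyl ester 14 (not isolated)
Conditions: Me3SiCl/Et3N (premixed, HCl-free), LiN(SiMe3)2, THF, −78 °C → rt; PhMe, 60 °C if conversion is incomplete; aq. NaH2PO4
Reagents that add atoms: none
Why: LiN(SiMe3)2 removes the only α-hydrogen (on C1) in the presence of Me3SiCl, so the enolate is O-silylated to 13 as it forms; this is an Ireland–Claisen rearrangement with internal quench, closest to the known ring contraction of alkenyl-lactone silyl ketene acetals to cycloalkenecarboxylic acids and to glycal-ester Claisen shifts in which the allyl terminus bears oxygen. In 13 the dioxolane keeps the C2–O bond near the plane of the ketene acetal, which denies the β-oxygen the overlap needed for E1cB and, because O2 and the alkenyl arm are trans, fixes the arm axial over the ring. On warming, the atoms C1=C7–O–C4–C5=C6 reorganise suprafacially in a concerted [3,3] shift: C1–C6 forms, C4–O breaks, C4=C5 and silyl ester 14 appear, and aqueous work-up gives acid 15. The cyclohexene is closed by sigmatropic exchange of the lactone C4–O bond for the C1–C6 bond inside a bridged, bicyclo[2.2.2]octane-like boat; it is not a nucleophilic cyclisation, so no Baldwin class applies, and the boat is the only array possible with C1 and C4 joined through C2–C3. C1 is controlled by C4: the new bond can only form on the ketene acetal face that carries the axial arm, so the (4R) centre is copied into C1 with the carboxyl on the face the ring oxygen leaves and O1 on the other. C6 is controlled by the alkene geometry: in the boat the Z tert-butoxy group takes the inner position pointing toward C2–C3, which after bonding is the face of O1, giving O1 and O6 cis. The step needs O-silylation before fragmentation and a concerted rather than ionic shift so that the Z information survives; the low temperature, the lithium counter-ion, the non-polar medium and the absence of Lewis acid secure this, and the donor alkoxy group lowers the barrier so that gentle warming should suffice.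

Step 8
Reactants: 15 (1R,2S,6S)-2-tert-butoxy-1,6-(isopropylidenedioxy)cyclohex-3-ene-1-carboxylic acid
Product: 16 [2-tert-butoxy-1,6-(isopropylidenedioxy)cyclohex-3-en-1-yl]methanol (ring configuration as in 15)
Conditions: LiAlH4, THF, 0 °C → reflux
Reagents that add atoms: none
Why: Hydride reduction of the carboxylic acid to the neopentyl-type primary alcohol C7–OH; acetal, tert-butyl ether and alkene are inert and no stereocentre is affected.

Step 9
Reactants: 16 [2-tert-butoxy-1,6-(isopropylidenedioxy)cyclohex-3-en-1-yl]methanol
Product: 17 [2-tert-butoxy-1,6-(isopropylidenedioxy)cyclohex-3-en-1-yl]methyl benzoate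
Conditions: BzCl, pyridine, DMAP (cat.), CH2Cl2, 0 °C → rt
Reagents that add atoms: benzoyl chloride, O=C(Cl)c1ccccc1
Why: DMAP-catalysed acylation of the only free hydroxyl installs the C7 benzoate of the target.

Step 10
Reactants: 17 [2-tert-butoxy-1,6-(isopropylidenedioxy)cyclohex-3-en-1-yl]methyl benzoate
Product: 18 (2-tert-butoxy-1,6-dihydroxycyclohex-3-en-1-yl)methyl benzoate (O1 and O6 cis, O2 trans to O1)
Conditions: AcOH/H2O (4:1), 45 °C
Reagents that add atoms: none
Why: Acid-catalysed acetal hydrolysis: the strained trans-fused dioxolane is cleaved by aqueous acetic acid, which is too weak to ionise the tert-butyl ether or to move the primary benzoate.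

Step 11
Reactants: 18 (2-tert-butoxy-1,6-dihydroxycyclohex-3-en-1-yl)methyl benzoate
Product: 19 (2-tert-butoxy-1-hydroxy-6-oxocyclohex-3-en-1-yl)methyl benzoate
Conditions: IBX, DMSO, rt
Reagents that add atoms: none
Why: IBX oxidation of the secondary C2 alcohol: the tertiary C1 hydroxyl cannot be oxidised, IBX turns vicinal diols into α-ketols without glycol cleavage, and the neutral medium should keep the β,γ-double bond out of conjugation.

Step 12
Reactants: 19 (2-tert-butoxy-1-hydroxy-6-oxocyclohex-3-en-1-yl)methyl benzoate
Product: 20 (2-tert-butoxy-1,3,4-trihydroxy-6-oxocyclohexyl)methyl benzoate (configuration at C1, C4, C5, C6 as in 22)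
Conditions: OsO4 (2 mol%), N-methylmorpholine N-oxide, acetone/H2O, 0 °C
Reagents that add atoms: osmium tetroxide, O=[Os](=O)(=O)=O; N-methylmorpholine N-oxide, C[N+]1([O-])CCOCC1; water, O
Why: Upjohn dihydroxylation: suprafacial [3+2] addition gives the cis-4,5-diol, and attack should come anti to the allylic tert-butoxy group on C6, the usual outcome for allylic ethers; with the acetal gone the ring can take the half-chair with the CH2OBz arm equatorial, in which the axial C1 hydroxyl and the tert-butoxy group both shield the lower face and the sp2 C2 leaves the upper face open, which sets C4 and C5.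

Step 13
Reactants: 20 (2-tert-butoxy-1,3,4-trihydroxy-6-oxocyclohexyl)methyl benzoate
Product: 21 [3-(benzoyloxy)-2-tert-butoxy-1,4-dihydroxy-6-oxocyclohexyl]methyl benzoate (benzoate on O5)
Conditions: Me2SnCl2 (5 mol%), BzCl, i-Pr2NEt, THF, 0 °C → rt
Reagents that add atoms: benzoyl chloride, O=C(Cl)c1ccccc1
Why: Organotin-catalysed regioselective monoacylation of a cis-1,2-diol through a dimethylstannylene acetal formed in situ: in the chair with CH2OBz and the tert-butoxy group equatorial, O5 is equatorial and O4 axial, and stannylene activation raises the nucleophilicity of the equatorial oxygen next to an axial one, as in the 3-O-benzoylation of manno- and galacto-pyranosides; the tertiary C1 hydroxyl is inert.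

Step 14
Reactants: 21 [3-(benzoyloxy)-2-tert-butoxy-1,4-dihydroxy-6-oxocyclohexyl]methyl benzoate
Product: 22 [(1S,2S,3R,4R)-3-(benzoyloxy)-1,2,4-trihydroxy-6-oxocyclohexyl]methyl benzoate (target)
Conditions: CF3CO2H/CH2Cl2 (1:3), 0 °C → rt
Reagents that add atoms: none
Why: Acidolysis of the tert-butyl ether (loss of the tert-butyl cation as 2-methylpropene) frees the C6 hydroxyl; brief exposure at low temperature is chosen to avoid dehydration of the β-hydroxy ketone and acyl migration.

## Compound list

1 | 2-deoxy-D-ribose (2-deoxy-D-erythro-pentose, drawn open-chain) | O=CC[C@H](O)[C@H](O)CO | starting material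
2 | 2-deoxy-3,4-O-isopropylidene-D-erythro-pentopyranose (lactol, both anomers) | OC1C[C@@H]2OC(C)(C)O[C@@H]2CO1 | intermediate
3 | 2-deoxy-3,4-O-isopropylidene-D-erythro-pentono-1,5-lactone | O=C1C[C@@H]2OC(C)(C)O[C@@H]2CO1 | intermediate
4 | tert-butoxyacetylene | C#COC(C)(C)C | starting material
5 | lithium tert-butoxyacetylide (not isolated) | [Li]C#COC(C)(C)C | intermediate
6 | 1-C-(tert-butoxyethynyl)-2-deoxy-3,4-O-isopropylidene-D-erythro-pentopyranose (cyclic hemiketal, both anomers) | OC1(C#COC(C)(C)C)C[C@@H]2OC(C)(C)O[C@@H]2CO1 | intermediate
7 | (5S,6R)-1-tert-butoxy-7-hydroxy-5,6-(isopropylidenedioxy)hept-1-yn-3-one (open-chain tautomer of 6, not isolated) | OC[C@H]1OC(C)(C)O[C@H]1CC(=O)C#COC(C)(C)C | intermediate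
8 | (3R,5S,6R)-1-tert-butoxy-5,6-(isopropylidenedioxy)hept-1-yne-3,7-diol | OC[C@H]1OC(C)(C)O[C@H]1C[C@@H](O)C#COC(C)(C)C | intermediate
9 | (2S,3S,5R)-7-tert-butoxy-5-hydroxy-2,3-(isopropylidenedioxy)hept-6-ynal (not isolated) | O=C[C@H]1OC(C)(C)O[C@H]1C[C@@H](O)C#COC(C)(C)C | intermediate
10 | lactol of 11: 6-(tert-butoxyethynyl)-3,4-(isopropylidenedioxy)oxan-2-ol (not isolated) | OC1O[C@@H](C#COC(C)(C)C)C[C@@H]2OC(C)(C)O[C@H]12 | intermediate
11 | (3S,4S,6R)-6-(tert-butoxyethynyl)-3,4-(isopropylidenedioxy)oxan-2-one | O=C1O[C@@H](C#COC(C)(C)C)C[C@@H]2OC(C)(C)O[C@H]12 | intermediate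
12 | (3S,4S,6R)-6-[(Z)-2-tert-butoxyethenyl]-3,4-(isopropylidenedioxy)oxan-2-one (Claisen precursor; 7-O-tert-butyl-4,6-dideoxy-2,3-O-isopropylidene-hept-6-enono-1,5-lactone) | O=C1O[C@@H](/C=C\OC(C)(C)C)C[C@@H]2OC(C)(C)O[C@H]12 | intermediate
13 | trimethylsilyl ketene acetal of 12 (not isolated) | C[Si](C)(C)OC1=C2OC(C)(C)O[C@H]2C[C@H](/C=C\OC(C)(C)C)O1 | intermediate
14 | trimethylsilyl ester of 15 (not isolated) | C[Si](C)(C)OC(=O)[C@@]12OC(C)(C)O[C@H]1CC=C[C@@H]2OC(C)(C)C | intermediate
15 | (1R,2S,6S)-2-tert-butoxy-1,6-(isopropylidenedioxy)cyclohex-3-ene-1-carboxylic acid (Claisen product; O1/O6 cis, trans-fused acetonide on O1/O2) | OC(=O)[C@@]12OC(C)(C)O[C@H]1CC=C[C@@H]2OC(C)(C)C | intermediate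
16 | [2-tert-butoxy-1,6-(isopropylidenedioxy)cyclohex-3-en-1-yl]methanol (ring configuration as in 15) | OC[C@@]12OC(C)(C)O[C@H]1CC=C[C@@H]2OC(C)(C)C | intermediate
17 | [2-tert-butoxy-1,6-(isopropylidenedioxy)cyclohex-3-en-1-yl]methyl benzoate | O=C(OC[C@@]12OC(C)(C)O[C@H]1CC=C[C@@H]2OC(C)(C)C)c1ccccc1 | intermediate
18 | (2-tert-butoxy-1,6-dihydroxycyclohex-3-en-1-yl)methyl benzoate (O1/O6 cis, O2 trans to O1) | O=C(OC[C@@]1(O)[C@@H](O)CC=C[C@@H]1OC(C)(C)C)c1ccccc1 | intermediate
19 | (2-tert-butoxy-1-hydroxy-6-oxocyclohex-3-en-1-yl)methyl benzoate | O=C(OC[C@@]1(O)C(=O)CC=C[C@@H]1OC(C)(C)C)c1ccccc1 | intermediate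
20 | (2-tert-butoxy-1,3,4-trihydroxy-6-oxocyclohexyl)methyl benzoate (C1, C4, C5, C6 as in 22) | O=C(OC[C@@]1(O)C(=O)C[C@@H](O)[C@@H](O)[C@@H]1OC(C)(C)C)c1ccccc1 | intermediate
21 | [3-(benzoyloxy)-2-tert-butoxy-1,4-dihydroxy-6-oxocyclohexyl]methyl benzoate (C1, C4, C5, C6 as in 22) | O=C(OC[C@@]1(O)C(=O)C[C@@H](O)[C@@H](OC(=O)c2ccccc2)[C@@H]1OC(C)(C)C)c1ccccc1 | intermediate
22 | [(1S,2S,3R,4R)-3-(benzoyloxy)-1,2,4-trihydroxy-6-oxocyclohexyl]methyl benzoate, CNP0127041.1 | O=C(OC[C@@]1(O)C(=O)C[C@@H](O)[C@@H](OC(=O)c2ccccc2)[C@@H]1O)c1ccccc1 | target

## Step count and least certain steps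

Total: 14 steps. Longest linear sequence: 14 steps (1 → 22); the second building block 4 enters in step 3.

**Step 7 (key step).** The dioxolane may open by β-elimination before the enolate is silylated. The shift may also be slow, because the dioxolane must become trans-fused in the boat; this would leave time for ionisation of the donor-substituted allylic C4–O bond and loss of the Z information.

Fallback: open-chain silyl ethers on O1 and O2 instead of the cyclic acetal. It sets out from 1 and returns at 18. Fischer glycosidation (MeOH, HCl) would give methyl 2-deoxy-D-erythro-pentopyranoside F1. Silylation (TBSOTf, 2,6-lutidine) would give the bis-silyl glycoside F2, and mild hydrolysis (AcOH/H2O/THF) the bis-silyl lactol F3. The operations of steps 2 to 9, in the same order, would then lead through bis-silyl lactone F4, alkynyl hemiketal F5, (R)-carbinol diol F6, alkynyl lactone F7, (Z)-enol ether lactone F8, rearranged acid F9 and primary alcohol F10 to benzoate F11. HF·pyridine would remove both silyl ethers and give 18.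

**Step 4.** Hydride transfer may be slow or poorly face-selective, because the ketone is partly stored as the cyclic hemiketal and the alkoxy-alkyne conjugation makes the carbonyl electron-rich; conjugate addition of the solvent may compete.

Fallback: lock the ketone open by O-silylation and reduce with a stoichiometric chiral borane. It sets out from 2 and returns at 8. Addition of 5 (2.5 equiv) to the lactol would give the epimeric open-chain diol F12. TBSCl/imidazole would silylate the primary hydroxyl to give silyl ether F13, and MnO2 would oxidise the propargylic alcohol to the open-chain ynone F14. Midland reduction with (R)-B-isopinocampheyl-9-BBN would give the (4R) carbinol F15, and Bu4NF would then release 8.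

**Step 12.** The β,γ-double bond may migrate into conjugation with the C2 ketone under the amine/N-oxide conditions. Attack syn to the tert-butoxy group is also possible if the ring reacts through the conformer with an axial CH2OBz arm.

Fallback: introduce the diol before the ketone and mask it during the oxidation. It sets out from 18 and returns at 20. OsO4/N-methylmorpholine N-oxide on 18 would give the tetraol F16. 2-Methoxypropene/PPTS would close the cis-4,5-acetonide F17, which leaves O1 and O2 free. IBX would give the α-ketol acetonide F18, and aqueous acetic acid would then release 20.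

**Step 13.** Regioselectivity may be poor if sterics (the tert-butoxy group next to O5) override tin activation. Acylation of O4 would be followed by β-elimination, and base could also move the benzoate from O5 to O4.

Fallback: protect, acylate and deprotect, using the same steric bias the other way round. It sets out from 20 and returns at 22. TESCl/imidazole at low temperature would silylate the less encumbered O4 to give the C4 triethylsilyl ether F19. BzCl/pyridine/DMAP would then give the O5 benzoate F20. Aqueous CF3CO2H in CH2Cl2 would remove the silyl and tert-butyl groups together to give 22.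

**Step 14.** Acid-promoted dehydration of the β-hydroxy ketone, or benzoate migration, may compete while the tert-butyl ether is slowly cleaved.

Fallback: remove the tert-butyl group before the aldol exists and finish with a milder acetal hydrolysis. It sets out from 17 and returns at 22. CF3CO2H/H2O would cleave acetal and tert-butyl ether together to give the triol F21. 2,2-Dimethoxypropane with camphorsulfonic acid would close the cis-fused acetonide on O1/O6, giving F22 with O2 free. IBX would give the ketone F23 and OsO4/N-methylmorpholine N-oxide the cis-diol F24. Me2SnCl2/BzCl/i-Pr2NEt would give the O5 benzoate F25, and aqueous acetic acid at 40 °C would release 22.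

## Further compounds

F1 | step 7 | methyl 2-deoxy-D-erythro-pentopyranoside | COC1C[C@H](O)[C@H](O)CO1
F2 | step 7 | methyl 3,4-bis-O-(tert-butyldimethylsilyl)-2-deoxy-D-erythro-pentopyranoside | COC1C[C@H](O[Si](C)(C)C(C)(C)C)[C@H](O[Si](C)(C)C(C)(C)C)CO1
F3 | step 7 | 3,4-bis-O-(tert-butyldimethylsilyl)-2-deoxy-D-erythro-pentopyranose | OC1C[C@H](O[Si](C)(C)C(C)(C)C)[C@H](O[Si](C)(C)C(C)(C)C)CO1
F4 | step 7 | 3,4-bis-O-(tert-butyldimethylsilyl)-2-deoxy-D-erythro-pentono-1,5-lactone | O=C1C[C@H](O[Si](C)(C)C(C)(C)C)[C@H](O[Si](C)(C)C(C)(C)C)CO1
F5 | step 7 | 1-C-(tert-butoxyethynyl)-3,4-bis-O-(tert-butyldimethylsilyl)-2-deoxy-D-erythro-pentopyranose | OC1(C#COC(C)(C)C)C[C@H](O[Si](C)(C)C(C)(C)C)[C@H](O[Si](C)(C)C(C)(C)C)CO1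
F6 | step 7 | (3R,5S,6R)-1-tert-butoxy-5,6-bis(tert-butyldimethylsilyloxy)hept-1-yne-3,7-diol | OC[C@@H](O[Si](C)(C)C(C)(C)C)[C@@H](O[Si](C)(C)C(C)(C)C)C[C@@H](O)C#COC(C)(C)C
F7 | step 7 | 6-(tert-butoxyethynyl)-3,4-bis(tert-butyldimethylsilyloxy)oxan-2-one | O=C1O[C@@H](C#COC(C)(C)C)C[C@H](O[Si](C)(C)C(C)(C)C)[C@@H]1O[Si](C)(C)C(C)(C)C
F8 | step 7 | 6-[(Z)-2-tert-butoxyethenyl]-3,4-bis(tert-butyldimethylsilyloxy)oxan-2-one | O=C1O[C@@H](/C=C\OC(C)(C)C)C[C@H](O[Si](C)(C)C(C)(C)C)[C@@H]1O[Si](C)(C)C(C)(C)C
F9 | step 7 | 2-tert-butoxy-1,6-bis(tert-butyldimethylsilyloxy)cyclohex-3-ene-1-carboxylic acid | OC(=O)[C@@]1(O[Si](C)(C)C(C)(C)C)[C@@H](O[Si](C)(C)C(C)(C)C)CC=C[C@@H]1OC(C)(C)C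
F10 | step 7 | [2-tert-butoxy-1,6-bis(tert-butyldimethylsilyloxy)cyclohex-3-en-1-yl]methanol | OC[C@@]1(O[Si](C)(C)C(C)(C)C)[C@@H](O[Si](C)(C)C(C)(C)C)CC=C[C@@H]1OC(C)(C)C
F11 | step 7 | [2-tert-butoxy-1,6-bis(tert-butyldimethylsilyloxy)cyclohex-3-en-1-yl]methyl benzoate | O=C(OC[C@@]1(O[Si](C)(C)C(C)(C)C)[C@@H](O[Si](C)(C)C(C)(C)C)CC=C[C@@H]1OC(C)(C)C)c1ccccc1
F12 | step 4 | (5S,6R)-1-tert-butoxy-5,6-(isopropylidenedioxy)hept-1-yne-3,7-diol (both C3 epimers) | OC[C@H]1OC(C)(C)O[C@H]1CC(O)C#COC(C)(C)C
F13 | step 4 | 7-O-(tert-butyldimethylsilyl) ether of F12 | CC(C)(C)[Si](C)(C)OC[C@H]1OC(C)(C)O[C@H]1CC(O)C#COC(C)(C)C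
F14 | step 4 | (5S,6R)-1-tert-butoxy-7-(tert-butyldimethylsilyloxy)-5,6-(isopropylidenedioxy)hept-1-yn-3-one | CC(C)(C)[Si](C)(C)OC[C@H]1OC(C)(C)O[C@H]1CC(=O)C#COC(C)(C)C
F15 | step 4 | (3R,5S,6R)-1-tert-butoxy-7-(tert-butyldimethylsilyloxy)-5,6-(isopropylidenedioxy)hept-1-yn-3-ol | CC(C)(C)[Si](C)(C)OC[C@H]1OC(C)(C)O[C@H]1C[C@@H](O)C#COC(C)(C)C
F16 | step 12 | (2-tert-butoxy-1,3,4,6-tetrahydroxycyclohexyl)methyl benzoate | O=C(OC[C@@]1(O)[C@@H](O)C[C@@H](O)[C@@H](O)[C@@H]1OC(C)(C)C)c1ccccc1
F17 | step 12 | 4,5-O-isopropylidene derivative of F16 (target numbering) | O=C(OC[C@@]1(O)[C@@H](O)C[C@H]2OC(C)(C)O[C@H]2[C@@H]1OC(C)(C)C)c1ccccc1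
F18 | step 12 | 4,5-O-isopropylidene derivative of 20 | O=C(OC[C@@]1(O)C(=O)C[C@H]2OC(C)(C)O[C@H]2[C@@H]1OC(C)(C)C)c1ccccc1
F19 | step 13 | 4-O-triethylsilyl ether of 20 | O=C(OC[C@@]1(O)C(=O)C[C@@H](O[Si](CC)(CC)CC)[C@@H](O)[C@@H]1OC(C)(C)C)c1ccccc1
F20 | step 13 | 4-O-triethylsilyl ether of 21 | O=C(OC[C@@]1(O)C(=O)C[C@@H](O[Si](CC)(CC)CC)[C@@H](OC(=O)c2ccccc2)[C@@H]1OC(C)(C)C)c1ccccc1
F21 | step 14 | (1,2,6-trihydroxycyclohex-3-en-1-yl)methyl benzoate (O1/O6 cis; target C1, C6, C2) | O=C(OC[C@@]1(O)[C@@H](O)CC=C[C@@H]1O)c1ccccc1
F22 | step 14 | 1,6-O-isopropylidene derivative of F21 (target numbering; O2 free) | O=C(OC[C@]12OC(C)(C)O[C@H]1C=CC[C@@H]2O)c1ccccc1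
F23 | step 14 | C2 ketone of F22 | O=C(OC[C@]12OC(C)(C)O[C@H]1C=CCC2=O)c1ccccc1
F24 | step 14 | cis-4,5-diol of F23 | O=C(OC[C@]12OC(C)(C)O[C@H]1[C@H](O)[C@H](O)CC2=O)c1ccccc1
F25 | step 14 | 5-O-benzoate of F24 (1,6-O-isopropylidene derivative of 22) | O=C(OC[C@]12OC(C)(C)O[C@H]1[C@H](OC(=O)c3ccccc3)[C@H](O)CC2=O)c1ccccc1
A1 | alternative 1 | acyclic C4,C5-dialdehyde with C1/C6 acetonide, C2 dioxolane ketal and C7 benzoate | O=C[C@@H]1OC(C)(C)O[C@]1(COC(=O)c2ccccc2)C2(CC=O)OCCO2
A2 | alternative 1 | cis-4,5-diol with C1/C6 acetonide and C2 dioxolane ketal | O=C(OC[C@]12OC(C)(C)O[C@H]1[C@H](O)[C@H](O)CC23OCCO3)c1ccccc1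
A3 | alternative 2 | C1 ketone with C2 dimethyl ketal, O4 and O6 silyl ethers, O5 p-methoxybenzyl ether | O=C1C(OC)(OC)C[C@@H](O[Si](C)(C)C(C)(C)C)[C@@H](OCc2ccc(OC)cc2)[C@@H]1O[Si](C)(C)C(C)(C)C
A4 | alternative 2 | C1 spiro-oxirane of A3 | C1O[C@@]12C(OC)(OC)C[C@@H](O[Si](C)(C)C(C)(C)C)[C@@H](OCc3ccc(OC)cc3)[C@@H]2O[Si](C)(C)C(C)(C)C
A5 | alternative 3 | methyl C4-branched hex-5-enopyranoside (sugar C2 benzoate, C3 benzyl ether, C4 hydroxyl and benzoyloxymethyl) | COC1OC(=C)[C@](O)(COC(=O)c2ccccc2)[C@@H](OCc2ccccc2)[C@@H]1OC(=O)c1ccccc1
A6 | alternative 3 | 6-O-benzyl ether of 22 | O=C(OC[C@@]1(O)C(=O)C[C@@H](O)[C@@H](OC(=O)c2ccccc2)[C@@H]1OCc1ccccc1)c1ccccc1
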